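## Retrosynthetic overview
1. The C16–C17 and N1–C17 bonds are cut together. The tetrahydropyridine comes from a (Z)-vinylsilane-terminated iminium cyclisation at N1 of a 13-membered spermidine lactam. Oct-1-yn-3-one serves as the 3-oxooctanal equivalent, and C13 relays its configuration to C17 (2,6-trans).
2. The 13-membered lactam is cut at N10–C11. This leads back to an eight-membered 1,5-diazocan-2-one with a masked 4-aminobutyl arm on N5 (transamidative ring expansion). The ring expansion and the six-ring closure are run in one flask.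
3. The diazocanone comes from an N-(3-chloropropyl) β-lactam and mono-trifluoroacetylated putrescine, by amination followed by 4→8 ring expansion.
4. The β-lactam comes from 4-acetoxyazetidin-2-one and a silylpropargyl zinc reagent. Lipase resolution fixes C13 and semi-hydrogenation fixes the Z-vinylsilane.
5. Ring order: the four-membered ring is bought, then eight, then thirteen and six in the same operation.

Atom labels (N-1, N-5, N-10, C-13, C-17) follow the name of the target, (13R,17S)-17-(2-oxoheptyl)-1,5,10-triazabicyclo[11.4.0]heptadec-15-en-11-one. The two ring substituents are trans. Systematic names of monocyclic intermediates keep their own numbering.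

Assumption: Candida antarctica lipase B leaves the (R)-lactam untouched, as it does for spatially analogous 4-substituted azetidin-2-ones.

## Route

Step 1
Reactants: 1 4-acetoxyazetidin-2-one (racemic); 2 3-bromo-1-(trimethylsilyl)prop-1-yne
Product: 5 rac-4-[3-(trimethylsilyl)prop-2-yn-1-yl]azetidin-2-one, via allenylzinc bromide 3 (not isolated), via azet-2(3H)-one 4 (not isolated)
Conditions: Zn dust (3 equiv), 2 (2.5 equiv), THF, 0 °C to rt; then 1, rt, 3 h; aq NH4Cl
Reagents that add atoms: none
Why: Barbier-type elimination–addition, in which one equivalent of 3 deprotonates N–H so that acetate leaves to give N-acylimine 4, and a second equivalent adds by SE2' through its CH2 terminus because the silyl group blocks the allenyl product; the new stereocentre is racemic at this stage.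

Step 2
Reactants: 5 rac-4-[3-(trimethylsilyl)prop-2-yn-1-yl]azetidin-2-one
Product: 6 (R)-4-[3-(trimethylsilyl)prop-2-yn-1-yl]azetidin-2-one
Conditions: immobilised Candida antarctica lipase B, H2O (0.6 equiv), i-Pr2O, 60 °C, to 52–55% conversion; filter, chromatography
Reagents that add atoms: none
Why: Lipase-catalysed enantioselective ring cleavage of a β-lactam (kinetic resolution), in which the (S)-lactam is hydrolysed to the insoluble amino acid and running slightly past half conversion leaves the (R)-lactam in high ee, which fixes C-13.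

Step 3
Reactants: 6 (R)-4-[3-(trimethylsilyl)prop-2-yn-1-yl]azetidin-2-one
Product: 7 (R)-4-[(Z)-3-(trimethylsilyl)prop-2-en-1-yl]azetidin-2-one
Conditions: H2 (1 atm), 5% Pd/CaCO3 poisoned with Pb(OAc)2 (Lindlar type), quinoline, EtOAc, rt, stopped at 1 equiv H2
Reagents that add atoms: none
Why: Semi-hydrogenation of a silylalkyne by syn delivery of H2 on poisoned Pd gives the Z-vinylsilane that the later cyclisation needs, and the stereocentre is not touched.

Step 4
Reactants: 7 (R)-4-[(Z)-3-(trimethylsilyl)prop-2-en-1-yl]azetidin-2-one; 8 1-bromo-3-chloropropane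
Product: 9 (R)-1-(3-chloropropyl)-4-[(Z)-3-(trimethylsilyl)prop-2-en-1-yl]azetidin-2-one
Conditions: 8 (3 equiv), powdered KOH, Bu4NBr (cat.), THF, 0 °C to rt
Reagents that add atoms: none
Why: Phase-transfer N-alkylation (SN2) of the lactam anion at the bromide end, bromide being the better leaving group, and C-4–H is not acidic so the configuration holds.

Step 5
Reactants: 10 butane-1,4-diamine; 11 ethyl trifluoroacetate
Product: 12 N-(4-aminobutyl)-2,2,2-trifluoroacetamide
Conditions: 10 (5 equiv), 11 (1 equiv), MeOH, 0 °C to rt; excess 10 distilled off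
Reagents that add atoms: none
Why: Aminolysis of an activated ester, with the excess of the diamine enforcing mono-acylation.

Step 6
Reactants: 9 (R)-1-(3-chloropropyl)-4-[(Z)-3-(trimethylsilyl)prop-2-en-1-yl]azetidin-2-one; 12 N-(4-aminobutyl)-2,2,2-trifluoroacetamide
Product: 14 (R)-2,2,2-trifluoro-N-(4-{2-oxo-4-[(Z)-3-(trimethylsilyl)prop-2-en-1-yl]-1,5-diazocan-1-yl}butyl)acetamide, via aminopropyl azetidinone 13 (not isolated)
Conditions: 12 (3 equiv), NaI (0.2 equiv), NaHCO3 (2 equiv), MeCN, 80 °C, 24 h
Reagents that add atoms: none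
Why: Iodide-assisted SN2 amination gives secondary amine 13, whose nitrogen sits three carbons from the strained lactam nitrogen and so attacks the β-lactam carbonyl through a six-membered tetrahedral intermediate (transamidative 4→8 ring expansion), which acylates N-5, frees N-1 as the only amine and leaves C-13 untouched.

Step 7
Reactants: 15 oct-1-yn-3-ol (racemic)
Product: 16 oct-1-yn-3-one
Conditions: IBX (1.5 equiv), EtOAc, 80 °C, 3 h; filter; used as a solution
Reagents that add atoms: none
Why: Hypervalent-iodine (IBX) oxidation of a propargylic alcohol stops cleanly at the ynone under neutral conditions, and the carbinol stereocentre disappears.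

Step 8
Reactants: 14 (R)-2,2,2-trifluoro-N-(4-{2-oxo-4-[(Z)-3-(trimethylsilyl)prop-2-en-1-yl]-1,5-diazocan-1-yl}butyl)acetamide; 16 oct-1-yn-3-one
Product: 21 (13R,17S)-17-(2-oxoheptyl)-1,5,10-triazabicyclo[11.4.0]heptadec-15-en-11-one, via aminobutyl diazocanone 17 (not isolated), via thirteen-membered lactam 18 (not isolated), via N-5 Boc lactam 19 (not isolated), via N-1 enaminone 20 (not isolated)
Conditions: one flask: 7 M NH3/MeOH, 60 °C (sealed), 36 h, evaporate (toluene chase); Boc2O (1.0 equiv), CH2Cl2, -10 °C, 1 h; 16 (1.1 equiv), rt, 2 h; TFA/CH2Cl2 1:4 (dry), 0 to 40 °C, 12 h; cold aq K2CO3, rapid extraction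
Reagents that add atoms: none
Why: Proposed new method: ammonolysis frees the primary amine of 17, which attacks the strained tertiary eight-ring lactam through a seven-membered tetrahedral intermediate and expels N-5 to give 18 without high dilution (transamidative "zip" ring expansion, known for N-(aminoalkyl) lactams); Boc2O then takes the unhindered N-5, so the ynone can add only to N-1 (amine–ynone conjugate addition); in TFA the Boc group falls off and N-5 stays protonated, the enaminone is protonated to the β-keto iminium ion (as in the activated-alkyne variant of the Pictet–Spengler reaction), and the (Z)-vinylsilane attacks it through a chair in which the C-13 side chain is axial to avoid A(1,3) strain with the N-1 chain and the oxoheptyl group is equatorial, so loss of silicon places the alkene only at C15=C16 and sets C-17 trans to C-13 (closest known type: the vinylsilane-terminated iminium cyclisation or aza-silyl-Prins reaction, which gives 2,6-trans-tetrahydropyridines).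

## Compound list
1 | 4-acetoxyazetidin-2-one (racemic) | CC(=O)OC1CC(=O)N1 | starting material
2 | 3-bromo-1-(trimethylsilyl)prop-1-yne | C[Si](C)(C)C#CCBr | starting material
3 | [1-(trimethylsilyl)propa-1,2-dien-1-yl]zinc bromide | C=C=C([Zn]Br)[Si](C)(C)C | intermediate
4 | azet-2(3H)-one | O=C1CC=N1 | intermediate
5 | rac-4-[3-(trimethylsilyl)prop-2-yn-1-yl]azetidin-2-one | C[Si](C)(C)C#CCC1CC(=O)N1 | intermediate
6 | (R)-4-[3-(trimethylsilyl)prop-2-yn-1-yl]azetidin-2-one | C[Si](C)(C)C#CC[C@@H]1CC(=O)N1 | intermediate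
7 | (R)-4-[(Z)-3-(trimethylsilyl)prop-2-en-1-yl]azetidin-2-one | C[Si](C)(C)/C=C\C[C@@H]1CC(=O)N1 | intermediate
8 | 1-bromo-3-chloropropane | ClCCCBr | starting material
9 | (R)-1-(3-chloropropyl)-4-[(Z)-3-(trimethylsilyl)prop-2-en-1-yl]azetidin-2-one | C[Si](C)(C)/C=C\C[C@@H]1CC(=O)N1CCCCl | intermediate
10 | butane-1,4-diamine | NCCCCN | starting material
11 | ethyl trifluoroacetate | CCOC(=O)C(F)(F)F | starting material
12 | N-(4-aminobutyl)-2,2,2-trifluoroacetamide | NCCCCNC(=O)C(F)(F)F | intermediate
13 | (R)-2,2,2-trifluoro-N-{4-[(3-{2-oxo-4-[(Z)-3-(trimethylsilyl)prop-2-en-1-yl]azetidin-1-yl}propyl)amino]butyl}acetamide | C[Si](C)(C)/C=C\C[C@@H]1CC(=O)N1CCCNCCCCNC(=O)C(F)(F)F | intermediate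
14 | (R)-2,2,2-trifluoro-N-(4-{2-oxo-4-[(Z)-3-(trimethylsilyl)prop-2-en-1-yl]-1,5-diazocan-1-yl}butyl)acetamide | C[Si](C)(C)/C=C\C[C@@H]1CC(=O)N(CCCCNC(=O)C(F)(F)F)CCCN1 | intermediate
15 | oct-1-yn-3-ol (racemic) | CCCCCC(O)C#C | starting material
16 | oct-1-yn-3-one | CCCCCC(=O)C#C | intermediate
17 | (R)-1-(4-aminobutyl)-4-[(Z)-3-(trimethylsilyl)prop-2-en-1-yl]-1,5-diazocan-2-one | C[Si](C)(C)/C=C\C[C@@H]1CC(=O)N(CCCCN)CCCN1 | intermediate
18 | (R)-6-[(Z)-3-(trimethylsilyl)prop-2-en-1-yl]-1,5,9-triazacyclotridecan-8-one | C[Si](C)(C)/C=C\C[C@@H]1CC(=O)NCCCCNCCCN1 | intermediate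
19 | tert-butyl (R)-8-oxo-6-[(Z)-3-(trimethylsilyl)prop-2-en-1-yl]-1,5,9-triazacyclotridecane-1-carboxylate | C[Si](C)(C)/C=C\C[C@@H]1CC(=O)NCCCCN(C(=O)OC(C)(C)C)CCCN1 | intermediate
20 | tert-butyl (R)-8-oxo-5-[(E)-3-oxooct-1-en-1-yl]-6-[(Z)-3-(trimethylsilyl)prop-2-en-1-yl]-1,5,9-triazacyclotridecane-1-carboxylate | C[Si](C)(C)/C=C\C[C@@H]1CC(=O)NCCCCN(C(=O)OC(C)(C)C)CCCN1/C=C/C(=O)CCCCC | intermediate
21 | (13R,17S)-17-(2-oxoheptyl)-1,5,10-triazabicyclo[11.4.0]heptadec-15-en-11-one | CCCCCC(=O)C[C@H]1C=CC[C@@H]2CC(=O)NCCCCNCCCN21 | target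

## Count and risks
Total steps: 8. Longest linear sequence: 6 (steps 1, 2, 3, 4, 6, 8).

**Step 8.**
- Risks:
  - The 8→13 ring expansion may be slow at 60 °C.
  - Boc2O may not fully discriminate N-5 from N-1.
  - A protonated enaminone is a weaker electrophile than a plain iminium ion, so protodesilylation or a 2-aza-Cope leak could compete.
  - The free-base product can epimerise at C-17 by retro-aza-Michael reaction, hence the acid finish and cold work-up.
- Fallback: it sets out from 14 and 16 and comes back at 21, closing the six-membered ring first and the macrocycle last.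
  - Ynone 16 is added to 14 while N-1 is its only amine, giving the diazocanone N-1 enaminone F1.
  - TFA/CH2Cl2 cyclises this to the 6/8-bicyclic amino ketone F2.
  - Ethylene glycol and TsOH in benzene mask the ketone as the dioxolane-protected bicycle F3.
  - At this point no enaminone, vinylsilane or free β-amino ketone is left. Trifluoroacetamide removal and ring expansion can therefore be forced (7 M NH3/MeOH, 100 °C, sealed) to the ring-expanded dioxolane F4.
  - 1 M HCl at rt then releases 21.

**Step 2.**
- Risks: the lipase may accept this 4-alkyl lactam slowly or with a modest selectivity factor.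
- Fallback: it sets out from 5 and comes back at 6. The racemate is separated physically by preparative supercritical-fluid chromatography on an amylose tris(3,5-dimethylphenylcarbamate) phase instead of being resolved kinetically. New compounds on this path: none F0.

**Step 6.**
- Risks:
  - Substitution of a primary chloride by a primary amine at 80 °C can be sluggish.
  - The reaction can over-alkylate.
  - It can let 12 open the β-lactam intermolecularly.
- Fallback: it sets out from 7 and comes back at 13, forming the C–N bond by reductive amination instead of substitution.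
  - Lactam 7 is N-alkylated with 2-(2-bromoethyl)-1,3-dioxolane (KOH, Bu4NBr, THF) to the dioxolanylethyl azetidinone F5.
  - PPTS in wet acetone unmasks the azetidinone propanal F6.
  - 12 with NaBH(OAc)3 in ClCH2CH2Cl at rt gives 13, which ring-expands to 14 on warming in MeCN.

## Further compounds
F1 | step 8 | (R)-2,2,2-trifluoro-N-(4-{2-oxo-5-[(E)-3-oxooct-1-en-1-yl]-4-[(Z)-3-(trimethylsilyl)prop-2-en-1-yl]-1,5-diazocan-1-yl}butyl)acetamide | C[Si](C)(C)/C=C\C[C@@H]1CC(=O)N(CCCCNC(=O)C(F)(F)F)CCCN1/C=C/C(=O)CCCCC
F2 | step 8 | 2,2,2-trifluoro-N-{4-[(8R,12S)-6-oxo-12-(2-oxoheptyl)-1,5-diazabicyclo[6.4.0]dodec-10-en-5-yl]butyl}acetamide | CCCCCC(=O)C[C@H]1C=CC[C@@H]2CC(=O)N(CCCCNC(=O)C(F)(F)F)CCCN21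
F3 | step 8 | 2,2,2-trifluoro-N-(4-{(8R,12S)-6-oxo-12-[(2-pentyl-1,3-dioxolan-2-yl)methyl]-1,5-diazabicyclo[6.4.0]dodec-10-en-5-yl}butyl)acetamide | CCCCCC1(OCCO1)C[C@H]2C=CC[C@@H]3CC(=O)N(CCCCNC(=O)C(F)(F)F)CCCN32
F4 | step 8 | (13R,17S)-17-[(2-pentyl-1,3-dioxolan-2-yl)methyl]-1,5,10-triazabicyclo[11.4.0]heptadec-15-en-11-one | CCCCCC1(OCCO1)C[C@H]2C=CC[C@@H]3CC(=O)NCCCCNCCCN32
F0 | step 2 | none | none
F5 | step 6 | (R)-1-[2-(1,3-dioxolan-2-yl)ethyl]-4-[(Z)-3-(trimethylsilyl)prop-2-en-1-yl]azetidin-2-one | C[Si](C)(C)/C=C\C[C@@H]1CC(=O)N1CCC2OCCO2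
F6 | step 6 | (R)-3-{2-oxo-4-[(Z)-3-(trimethylsilyl)prop-2-en-1-yl]azetidin-1-yl}propanal | C[Si](C)(C)/C=C\C[C@@H]1CC(=O)N1CCC=O
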